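**Plan**

- Retrosynthesis: the bridging ketal C–O bond between coumarin O4 and the pyran carbon that carries the 3-methylbutanoyl group is cut first (back to an enol silane of a 2-acylpyran with a free coumarin 4-OH). Next the cyclopentene C=C is cut (back to an exocyclic methylene and an allyl group). Then the O–C and C–C bonds at the pyran O–CH carbon on coumarin C3 are cut together (back to a coumarin-3-carbaldehyde and a hydroxy allylsilane). Last, the chain is cut at the C–CH2Si bond, the ketone C–C bond and the aldol bond.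
- Feature used: in the pyran ring the O–CH carbon on coumarin C3 sits between the ring oxygen and the ring-fusion CH, and the next ring carbon (pyran C4, shared with the cyclopentene) is sp2. An oxocarbenium ion captured by a 2-substituted allylsilane leaves exactly this pattern.
- Forward: the chain is joined by an auxiliary-controlled aldol, a Weinreb ketone synthesis and an enol triflate/Grignard coupling. The pyran ring arises first (silyl-Prins), the cyclopentene second (ring-closing metathesis), and the 1,3-dioxin ring of the ketal last (epoxidation of the enol silane, capture by the coumarin hydroxyl).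
- Stereochemistry: the methyl-bearing pyran carbon comes from the syn aldol and the methyl-bearing cyclopentene carbon from an auxiliary-controlled allylation. The O–CH carbon and the ring-fusion carbon are set in the chair transition state of the key step by the (E)-oxocarbenium and (Z)-allylsilane geometries. The ketal carbon is fixed by the bridge.

Key step: step 17

Remark (assumption): the side-chain carbinol carbon ends as the ketone carbon, so its configuration is free, and the (R)-hydroxy acid is chosen because its aldehyde is the matched (Felkin–Anh) partner in the aldol step; pyran locants below are O1, C2 (future ketal carbon), C3 (methyl-bearing), C4 (sp2), C5 (ring fusion), C6 (on coumarin C3).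

**Route**

Step 1
Reactants: 1 (R)-2-hydroxy-4-methylpentanoic acid
Product: 2 methyl (R)-2-hydroxy-4-methylpentanoate
Conditions: MeOH, H2SO4 (cat.), reflux
Reagents that add atoms: methanol, CO
Why: Fischer esterification, which does not touch the α-stereocentre.

Step 2
Reactants: 2 methyl (R)-2-hydroxy-4-methylpentanoate
Product: 3 methyl (R)-2-[(tert-butyldimethylsilyl)oxy]-4-methylpentanoate
Conditions: t-BuMe2SiCl, imidazole, DMF, rt
Reagents that add atoms: tert-butyldimethylsilyl chloride, CC(C)(C)[Si](C)(C)Cl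
Why: Silylation of the secondary alcohol with silyl chloride and imidazole gives an ether that should survive the hydride, boron and organomagnesium steps.

Step 3
Reactants: 3 methyl (R)-2-[(tert-butyldimethylsilyl)oxy]-4-methylpentanoate
Product: 4 (R)-2-[(tert-butyldimethylsilyl)oxy]-4-methylpentanal
Conditions: i-Bu2AlH, CH2Cl2, −78 °C; aqueous work-up
Reagents that add atoms: none
Why: Partial hydride reduction of the α-silyloxy ester at −78 °C stops at the aluminium hemiacetal, which should release the aldehyde on work-up without racemisation.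

Step 4
Reactants: 5 (R)-4-benzyl-3-propanoyl-1,3-oxazolidin-2-one
Product: 7 (R)-4-benzyl-3-[(S)-2-methylpent-4-enoyl]-1,3-oxazolidin-2-one, via sodium Z-enolate 6 (not isolated)
Conditions: NaN(SiMe3)2, THF, −78 °C; then allyl iodide, −78 → −40 °C
Reagents that add atoms: allyl iodide, C=CCI
Why: Evans asymmetric alkylation, in which the chelated Z-enolate is allylated on the face away from the benzyl group and so sets the (S)-configured methyl-bearing carbon of the later cyclopentene.

Step 5
Reactants: 7 (R)-4-benzyl-3-[(S)-2-methylpent-4-enoyl]-1,3-oxazolidin-2-one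
Product: 8 (S)-2-methylpent-4-en-1-ol
Conditions: LiBH4, H2O (1 equiv), Et2O, 0 °C
Reagents that add atoms: none
Why: Hydride reduction of the N-acyl oxazolidinone (reductive removal of the auxiliary) should give the primary alcohol and the free auxiliary without touching the stereocentre.

Step 6
Reactants: 8 (S)-2-methylpent-4-en-1-ol
Product: 9 (S)-5-bromo-4-methylpent-1-ene
Conditions: CBr4, PPh3, CH2Cl2, 0 °C
Reagents that add atoms: carbon tetrabromide, BrC(Br)(Br)Br
Why: Appel bromination replaces the primary hydroxyl by SN2 at the CH2 group, away from the stereocentre.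

Step 7
Reactants: 10 (S)-4-benzyl-3-propanoyl-1,3-oxazolidin-2-one; 4 (R)-2-[(tert-butyldimethylsilyl)oxy]-4-methylpentanal
Product: 12 (S)-4-benzyl-3-[(2S,3S,4R)-4-[(tert-butyldimethylsilyl)oxy]-3-hydroxy-2,6-dimethylheptanoyl]-1,3-oxazolidin-2-one, via dibutylboron Z-enolate 11 (not isolated)
Conditions: Bu2BOTf, i-Pr2NEt, CH2Cl2, −78 → 0 °C; then 4, −78 → 0 °C; pH 7 buffer, MeOH, H2O2
Reagents that add atoms: none
Why: Evans syn aldol, in which the boron Z-enolate reacts through a Zimmerman–Traxler chair on the face fixed by the auxiliary while the (R)-silyloxy aldehyde is the matched Felkin–Anh (3,4-anti) partner, so the methyl- and hydroxyl-bearing carbons should be set as (2S,3S).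

Step 8
Reactants: 12 (S)-4-benzyl-3-[(2S,3S,4R)-4-[(tert-butyldimethylsilyl)oxy]-3-hydroxy-2,6-dimethylheptanoyl]-1,3-oxazolidin-2-one
Product: 13 (2S,3S,4R)-4-[(tert-butyldimethylsilyl)oxy]-3-hydroxy-N-methoxy-N,2,6-trimethylheptanamide
Conditions: MeNHOMe·HCl, AlMe3, CH2Cl2, −20 → 0 °C
Reagents that add atoms: N,O-dimethylhydroxylamine hydrochloride, CNOC.Cl
Why: Aluminium amide transamination of the β-hydroxy imide (Weinreb amide formation) is helped by the free hydroxyl and should remove the auxiliary without epimerisation.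

Step 9
Reactants: 13 (2S,3S,4R)-4-[(tert-butyldimethylsilyl)oxy]-3-hydroxy-N-methoxy-N,2,6-trimethylheptanamide
Product: 14 (2S,3S,4R)-4-[(tert-butyldimethylsilyl)oxy]-N-methoxy-N,2,6-trimethyl-3-[(triethylsilyl)oxy]heptanamide
Conditions: Et3SiCl, imidazole, DMF, 0 °C → rt
Reagents that add atoms: chlorotriethylsilane, CC[Si](Cl)(CC)CC
Why: Silylation of the secondary alcohol as a triethylsilyl ether, which can later be removed beside the tert-butyldimethylsilyl ether.

Step 10
Reactants: 9 (S)-5-bromo-4-methylpent-1-ene; 14 (2S,3S,4R)-4-[(tert-butyldimethylsilyl)oxy]-N-methoxy-N,2,6-trimethyl-3-[(triethylsilyl)oxy]heptanamide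
Product: 16 (4S,7S,8S,9R)-9-[(tert-butyldimethylsilyl)oxy]-4,7,11-trimethyl-8-[(triethylsilyl)oxy]dodec-1-en-6-one, via Grignard reagent 15 (not isolated)
Conditions: Mg, THF, rt; then 14, THF, −78 → 0 °C; aqueous NH4Cl
Reagents that add atoms: none
Why: Weinreb ketone synthesis, in which the magnesium chelate of the tetrahedral adduct holds until work-up, so the Grignard reagent should add only once and the ketone is formed with defined regiochemistry.

Step 11
Reactants: 16 (4S,7S,8S,9R)-9-[(tert-butyldimethylsilyl)oxy]-4,7,11-trimethyl-8-[(triethylsilyl)oxy]dodec-1-en-6-one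
Product: 18 (4S,5Z,7S,8S,9R)-9-[(tert-butyldimethylsilyl)oxy]-4,7,11-trimethyl-8-[(triethylsilyl)oxy]dodeca-1,5-dien-6-yl trifluoromethanesulfonate, via potassium Z-enolate 17 (not isolated)
Conditions: KN(SiMe3)2, THF, −78 °C; then PhNTf2, −78 → 0 °C
Reagents that add atoms: N-phenylbis(trifluoromethanesulfonimide), O=S(=O)(N(c1ccccc1)S(=O)(=O)C(F)(F)F)C(F)(F)F
Why: Kinetic deprotonation by the bulky amide at the unbranched CH2 should give the Z-enolate (oxygen cis to the alkyl chain, which avoids A(1,3) strain with the α-branched acyl substituent), and O-triflation traps it as the Z-enol triflate.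

Step 12
Reactants: 18 (4S,5Z,7S,8S,9R)-9-[(tert-butyldimethylsilyl)oxy]-4,7,11-trimethyl-8-[(triethylsilyl)oxy]dodeca-1,5-dien-6-yl trifluoromethanesulfonate
Product: 19 (4S,5Z,7R,8S,9R)-9-[(tert-butyldimethylsilyl)oxy]-4,7,11-trimethyl-8-[(triethylsilyl)oxy]-6-[(trimethylsilyl)methyl]dodeca-1,5-diene
Conditions: Me3SiCH2MgCl, Pd(PPh3)4 (cat.), THF, 0 °C → rt
Reagents that add atoms: (trimethylsilyl)methylmagnesium chloride, C[Si](C)(C)C[Mg]Cl
Why: Kumada coupling catalysed by zerovalent palladium replaces the triflate with retention of alkene geometry and should give the 2-substituted (Z)-allylsilane.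

Step 13
Reactants: 19 (4S,5Z,7R,8S,9R)-9-[(tert-butyldimethylsilyl)oxy]-4,7,11-trimethyl-8-[(triethylsilyl)oxy]-6-[(trimethylsilyl)methyl]dodeca-1,5-diene
Product: 20 (4S,5Z,7R,8S,9R)-9-[(tert-butyldimethylsilyl)oxy]-4,7,11-trimethyl-6-[(trimethylsilyl)methyl]dodeca-1,5-dien-8-ol
Conditions: pyridinium p-toluenesulfonate (cat.), MeOH/CH2Cl2, 0 °C
Reagents that add atoms: none
Why: Mild acid methanolysis (selective silyl ether solvolysis) should remove the more labile triethylsilyl group and leave the tert-butyldimethylsilyl ether and the allylsilane intact.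

Step 14
Reactants: 21 1-(2-hydroxy-6-methylphenyl)ethan-1-one
Product: 22 4-hydroxy-5-methyl-2H-chromen-2-one
Conditions: NaH, diethyl carbonate, toluene, 110 °C; then aqueous HCl
Reagents that add atoms: diethyl carbonate, CCOC(=O)OCC
Why: Claisen-type C-acylation of the ketone enolate with diethyl carbonate and lactonisation onto the phenoxide is the standard route from 2-hydroxyacetophenones to 4-hydroxycoumarins.

Step 15
Reactants: 22 4-hydroxy-5-methyl-2H-chromen-2-one
Product: 23 4-chloro-5-methyl-2-oxo-2H-chromene-3-carbaldehyde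
Conditions: POCl3, DMF, 0 → 60 °C; then ice/water
Reagents that add atoms: N,N-dimethylformamide, CN(C)C=O; phosphoryl chloride, O=P(Cl)(Cl)Cl; water, O
Why: Vilsmeier–Haack reaction, in which the chloroiminium reagent formylates the nucleophilic C3 and exchanges the 4-hydroxyl for chloride, the usual outcome with 4-hydroxycoumarins.

Step 16
Reactants: 23 4-chloro-5-methyl-2-oxo-2H-chromene-3-carbaldehyde
Product: 24 4-methoxy-5-methyl-2-oxo-2H-chromene-3-carbaldehyde
Conditions: MeOH, Et3N, CH2Cl2, 0 °C → rt
Reagents that add atoms: methanol, CO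
Why: Addition–elimination (nucleophilic vinylic substitution) of methanol at C4 of the vinylogous acid chloride, which is activated by the formyl and lactone carbonyl groups, should give the 4-methoxy aldehyde.

Step 17
Reactants: 20 (4S,5Z,7R,8S,9R)-9-[(tert-butyldimethylsilyl)oxy]-4,7,11-trimethyl-6-[(trimethylsilyl)methyl]dodeca-1,5-dien-8-ol; 24 4-methoxy-5-methyl-2-oxo-2H-chromene-3-carbaldehyde
Product: 26 3-[(2R,3R,5R,6S)-6-[(1R)-1-[(tert-butyldimethylsilyl)oxy]-3-methylbutyl]-5-methyl-4-methylidene-3-[(2S)-pent-4-en-2-yl]oxan-2-yl]-4-methoxy-5-methyl-2H-chromen-2-one, via oxocarbenium triflate 25 (not isolated)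
Conditions: Me3SiOTf, Et2O, −78 °C; aqueous NaHCO3 quench
Reagents that add atoms: none
Why: Me3SiOTf condenses the hydroxyl group of 20 with the formyl group of 24 to the (E)-oxocarbenium ion 25, the CH terminus of the allylsilane C=C attacks its carbon, and the β-silyl cation loses the silyl group to leave the exocyclic methylene on C4 (silyl-Prins, that is intramolecular silyl-modified Sakurai cyclisation; the closest known type is the pyran annulation of hydroxy allylsilanes with aldehydes to 2,6-cis-4-methylenetetrahydropyrans). The pyran ring closes in the 6-endo-trig mode through a chair, forming the O1–C6 and C5–C6 bonds. C6 is controlled by the (E)-geometry of the oxocarbenium ion, which places the coumarin equatorial and therefore cis to the equatorial side chain on C2; C5 is controlled by the (Z)-geometry of the alkene, which places the pentenyl chain equatorial and therefore trans to the coumarin. The chair that is needed carries the C3 methyl group axial, and this should be the favoured one, because an equatorial methyl group would eclipse the CH2SiMe3 group on C4 and the other chair would force the large C2 side chain into an axial position. The step also needs acetal formation at the formyl carbon instead of exchange of the 4-methoxy group, and ring closure that outruns protodesilylation: the peri 5-methyl group shields C4 of the coumarin, and the electron-rich allylsilane should trap the cation at −78 °C as soon as it forms.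

Step 18
Reactants: 26 3-[(2R,3R,5R,6S)-6-[(1R)-1-[(tert-butyldimethylsilyl)oxy]-3-methylbutyl]-5-methyl-4-methylidene-3-[(2S)-pent-4-en-2-yl]oxan-2-yl]-4-methoxy-5-methyl-2H-chromen-2-one
Product: 27 3-[(1R,3S,4R,7S,7aR)-3-[(1R)-1-[(tert-butyldimethylsilyl)oxy]-3-methylbutyl]-4,7-dimethyl-1,3,4,6,7,7a-hexahydrocyclopenta[c]pyran-1-yl]-4-methoxy-5-methyl-2H-chromen-2-one
Conditions: second-generation Grubbs catalyst RuCl2(=CHPh)(PCy3)(H2IMes) (cat.), CH2Cl2, 40 °C
Reagents that add atoms: none
Why: Ring-closing metathesis of the terminal alkene with the 1,1-disubstituted exocyclic methylene should close the cyclopentene (trisubstituted alkene) with loss of ethene and creates no stereocentre.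

Step 19
Reactants: 27 3-[(1R,3S,4R,7S,7aR)-3-[(1R)-1-[(tert-butyldimethylsilyl)oxy]-3-methylbutyl]-4,7-dimethyl-1,3,4,6,7,7a-hexahydrocyclopenta[c]pyran-1-yl]-4-methoxy-5-methyl-2H-chromen-2-one
Product: 28 3-[(1R,3S,4R,7S,7aR)-3-[(1R)-1-hydroxy-3-methylbutyl]-4,7-dimethyl-1,3,4,6,7,7a-hexahydrocyclopenta[c]pyran-1-yl]-4-methoxy-5-methyl-2H-chromen-2-one
Conditions: HF·pyridine, pyridine, THF, 0 °C → rt
Reagents that add atoms: none
Why: Desilylation with buffered HF (Si–F bond formation) should free the secondary alcohol without ionising the ether bond at the coumarin-bearing carbon.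

Step 20
Reactants: 28 3-[(1R,3S,4R,7S,7aR)-3-[(1R)-1-hydroxy-3-methylbutyl]-4,7-dimethyl-1,3,4,6,7,7a-hexahydrocyclopenta[c]pyran-1-yl]-4-methoxy-5-methyl-2H-chromen-2-one
Product: 29 3-[(1R,3S,4R,7S,7aR)-4,7-dimethyl-3-(3-methylbutanoyl)-1,3,4,6,7,7a-hexahydrocyclopenta[c]pyran-1-yl]-4-methoxy-5-methyl-2H-chromen-2-one
Conditions: Dess–Martin periodinane, pyridine, CH2Cl2, 0 °C → rt
Reagents that add atoms: none
Why: Dess–Martin oxidation should give the α-alkoxy ketone under near-neutral conditions and removes the side-chain carbinol stereocentre.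

Step 21
Reactants: 29 3-[(1R,3S,4R,7S,7aR)-4,7-dimethyl-3-(3-methylbutanoyl)-1,3,4,6,7,7a-hexahydrocyclopenta[c]pyran-1-yl]-4-methoxy-5-methyl-2H-chromen-2-one
Product: 30 3-[(1R,3S,4R,7S,7aR)-4,7-dimethyl-3-(3-methylbutanoyl)-1,3,4,6,7,7a-hexahydrocyclopenta[c]pyran-1-yl]-4-hydroxy-5-methyl-2H-chromen-2-one
Conditions: LiI, pyridine, 100 °C; then dilute aqueous HCl
Reagents that add atoms: none
Why: Nucleophilic (SN2) demethylation of the vinylogous methyl ester by iodide, in which the 4-oxidocoumarin is a carboxylate-like leaving group, should free the 4-hydroxyl, and any epimerisation next to the ketone is harmless because that carbon becomes sp2 in step 22.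

Step 22
Reactants: 30 3-[(1R,3S,4R,7S,7aR)-4,7-dimethyl-3-(3-methylbutanoyl)-1,3,4,6,7,7a-hexahydrocyclopenta[c]pyran-1-yl]-4-hydroxy-5-methyl-2H-chromen-2-one
Product: 32 3-[(1R,4R,7S,7aR)-3-{1-[(tert-butyldimethylsilyl)oxy]-3-methylbutylidene}-4,7-dimethyl-1,3,4,6,7,7a-hexahydrocyclopenta[c]pyran-1-yl]-4-hydroxy-5-methyl-2H-chromen-2-one, via bis-silyl ether 31 (not isolated)
Conditions: t-BuMe2SiOTf, Et3N, CH2Cl2, 0 °C → rt; then MeOH, NaHCO3, 0 °C
Reagents that add atoms: tert-butyldimethylsilyl trifluoromethanesulfonate, CC(C)(C)[Si](C)(C)OS(=O)(=O)C(F)(F)F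
Why: Soft enolisation with silyl triflate and amine under equilibrating conditions should place the silyl enol ether on the ring carbon (the more substituted and α-oxygenated, thermodynamic position), and brief methanolysis removes the labile silyl group from the acidic coumarin oxygen.

Step 23
Reactants: 32 3-[(1R,4R,7S,7aR)-3-{1-[(tert-butyldimethylsilyl)oxy]-3-methylbutylidene}-4,7-dimethyl-1,3,4,6,7,7a-hexahydrocyclopenta[c]pyran-1-yl]-4-hydroxy-5-methyl-2H-chromen-2-one
Product: 34 CNP0310889.1 (target), via silyloxy spiro-epoxide 33 (not isolated)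
Conditions: dimethyldioxirane (dried solution in acetone), CH2Cl2, −78 → −20 °C
Reagents that add atoms: dimethyldioxirane, CC1(C)OO1
Why: Rubottom-type oxidation in which dimethyldioxirane should epoxidise the electron-rich enol ether selectively, the alkoxy-epoxide opens at the ring carbon with help from the ring oxygen and is captured by the acidic 4-hydroxyl in a 6-membered closure (the way 1,2-anhydro sugars are opened by acidic hydroxyl groups), and loss of silanol leaves the ketone; the new ketal stereocentre can only form with the coumarin oxygen cis to the coumarin carbon because both belong to the same bridge.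

**Compound list**

1 | (R)-2-hydroxy-4-methylpentanoic acid | CC(C)C[C@@H](O)C(=O)O | starting material
2 | methyl (R)-2-hydroxy-4-methylpentanoate | CC(C)C[C@@H](O)C(=O)OC | intermediate
3 | methyl (R)-2-[(tert-butyldimethylsilyl)oxy]-4-methylpentanoate | CC(C)C[C@@H](O[Si](C)(C)C(C)(C)C)C(=O)OC | intermediate
4 | (R)-2-[(tert-butyldimethylsilyl)oxy]-4-methylpentanal | CC(C)C[C@@H](O[Si](C)(C)C(C)(C)C)C=O | intermediate
5 | (R)-4-benzyl-3-propanoyl-1,3-oxazolidin-2-one | CCC(=O)N1[C@H](Cc2ccccc2)COC1=O | starting material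
6 | sodium (Z)-enolate of 5, formed in the flask | C/C=C(\[O-])N1[C@H](Cc2ccccc2)COC1=O.[Na+] | intermediate
7 | (R)-4-benzyl-3-[(S)-2-methylpent-4-enoyl]-1,3-oxazolidin-2-one | C=CC[C@H](C)C(=O)N1[C@H](Cc2ccccc2)COC1=O | intermediate
8 | (S)-2-methylpent-4-en-1-ol | C=CC[C@H](C)CO | intermediate
9 | (S)-5-bromo-4-methylpent-1-ene | C=CC[C@H](C)CBr | intermediate
10 | (S)-4-benzyl-3-propanoyl-1,3-oxazolidin-2-one | CCC(=O)N1[C@@H](Cc2ccccc2)COC1=O | starting material
11 | dibutylboron (Z)-enolate of 10, formed in the flask | C/C=C(\OB(CCCC)CCCC)N1[C@@H](Cc2ccccc2)COC1=O | intermediate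
12 | (S)-4-benzyl-3-[(2S,3S,4R)-4-[(tert-butyldimethylsilyl)oxy]-3-hydroxy-2,6-dimethylheptanoyl]-1,3-oxazolidin-2-one | O=C(N1[C@@H](Cc2ccccc2)COC1=O)[C@@H](C)[C@H](O)[C@H](O[Si](C)(C)C(C)(C)C)CC(C)C | intermediate
13 | (2S,3S,4R)-4-[(tert-butyldimethylsilyl)oxy]-3-hydroxy-N-methoxy-N,2,6-trimethylheptanamide | CON(C)C(=O)[C@@H](C)[C@H](O)[C@H](O[Si](C)(C)C(C)(C)C)CC(C)C | intermediate
14 | (2S,3S,4R)-4-[(tert-butyldimethylsilyl)oxy]-N-methoxy-N,2,6-trimethyl-3-[(triethylsilyl)oxy]heptanamide | CON(C)C(=O)[C@@H](C)[C@H](O[Si](CC)(CC)CC)[C@H](O[Si](C)(C)C(C)(C)C)CC(C)C | intermediate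
15 | [(S)-2-methylpent-4-en-1-yl]magnesium bromide, formed in the flask | C=CC[C@H](C)C[Mg]Br | intermediate
16 | (4S,7S,8S,9R)-9-[(tert-butyldimethylsilyl)oxy]-4,7,11-trimethyl-8-[(triethylsilyl)oxy]dodec-1-en-6-one | C=CC[C@H](C)CC(=O)[C@@H](C)[C@H](O[Si](CC)(CC)CC)[C@H](O[Si](C)(C)C(C)(C)C)CC(C)C | intermediate
17 | potassium (Z)-enolate of 16 (enolate C5=C6), formed in the flask | C=CC[C@H](C)/C=C(\[O-])[C@@H](C)[C@H](O[Si](CC)(CC)CC)[C@H](O[Si](C)(C)C(C)(C)C)CC(C)C.[K+] | intermediate
18 | (4S,5Z,7S,8S,9R)-9-[(tert-butyldimethylsilyl)oxy]-4,7,11-trimethyl-8-[(triethylsilyl)oxy]dodeca-1,5-dien-6-yl trifluoromethanesulfonate | C=CC[C@H](C)/C=C(\OS(=O)(=O)C(F)(F)F)[C@@H](C)[C@H](O[Si](CC)(CC)CC)[C@H](O[Si](C)(C)C(C)(C)C)CC(C)C | intermediate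
19 | (4S,5Z,7R,8S,9R)-9-[(tert-butyldimethylsilyl)oxy]-4,7,11-trimethyl-8-[(triethylsilyl)oxy]-6-[(trimethylsilyl)methyl]dodeca-1,5-diene | C=CC[C@H](C)/C=C(\C[Si](C)(C)C)[C@@H](C)[C@H](O[Si](CC)(CC)CC)[C@H](O[Si](C)(C)C(C)(C)C)CC(C)C | intermediate
20 | (4S,5Z,7R,8S,9R)-9-[(tert-butyldimethylsilyl)oxy]-4,7,11-trimethyl-6-[(trimethylsilyl)methyl]dodeca-1,5-dien-8-ol | C=CC[C@H](C)/C=C(\C[Si](C)(C)C)[C@@H](C)[C@H](O)[C@H](O[Si](C)(C)C(C)(C)C)CC(C)C | intermediate
21 | 1-(2-hydroxy-6-methylphenyl)ethan-1-one | CC(=O)c1c(C)cccc1O | starting material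
22 | 4-hydroxy-5-methyl-2H-chromen-2-one | Cc1cccc2oc(=O)cc(O)c12 | intermediate
23 | 4-chloro-5-methyl-2-oxo-2H-chromene-3-carbaldehyde | Cc1cccc2oc(=O)c(C=O)c(Cl)c12 | intermediate
24 | 4-methoxy-5-methyl-2-oxo-2H-chromene-3-carbaldehyde | Cc1cccc2oc(=O)c(C=O)c(OC)c12 | intermediate
25 | (E)-oxocarbenium trifluoromethanesulfonate from the hydroxyl oxygen of 20 and the formyl carbon of 24, formed in the flask | C=CC[C@H](C)/C=C(\C[Si](C)(C)C)[C@@H](C)[C@H](/[O+]=C/c1c(OC)c2c(C)cccc2oc1=O)[C@H](O[Si](C)(C)C(C)(C)C)CC(C)C.[O-]S(=O)(=O)C(F)(F)F | intermediate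
26 | 3-[(2R,3R,5R,6S)-6-[(1R)-1-[(tert-butyldimethylsilyl)oxy]-3-methylbutyl]-5-methyl-4-methylidene-3-[(2S)-pent-4-en-2-yl]oxan-2-yl]-4-methoxy-5-methyl-2H-chromen-2-one | O=c1oc2cccc(C)c2c(OC)c1[C@@H]3O[C@H]([C@H](O[Si](C)(C)C(C)(C)C)CC(C)C)[C@H](C)C(=C)[C@H]3[C@@H](C)CC=C | intermediate
27 | 3-[(1R,3S,4R,7S,7aR)-3-[(1R)-1-[(tert-butyldimethylsilyl)oxy]-3-methylbutyl]-4,7-dimethyl-1,3,4,6,7,7a-hexahydrocyclopenta[c]pyran-1-yl]-4-methoxy-5-methyl-2H-chromen-2-one | O=c1oc2cccc(C)c2c(OC)c1[C@@H]3O[C@H]([C@H](O[Si](C)(C)C(C)(C)C)CC(C)C)[C@H](C)C4=CC[C@H](C)[C@@H]34 | intermediate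
28 | 3-[(1R,3S,4R,7S,7aR)-3-[(1R)-1-hydroxy-3-methylbutyl]-4,7-dimethyl-1,3,4,6,7,7a-hexahydrocyclopenta[c]pyran-1-yl]-4-methoxy-5-methyl-2H-chromen-2-one | O=c1oc2cccc(C)c2c(OC)c1[C@@H]3O[C@H]([C@H](O)CC(C)C)[C@H](C)C4=CC[C@H](C)[C@@H]34 | intermediate
29 | 3-[(1R,3S,4R,7S,7aR)-4,7-dimethyl-3-(3-methylbutanoyl)-1,3,4,6,7,7a-hexahydrocyclopenta[c]pyran-1-yl]-4-methoxy-5-methyl-2H-chromen-2-one | O=c1oc2cccc(C)c2c(OC)c1[C@@H]3O[C@H](C(=O)CC(C)C)[C@H](C)C4=CC[C@H](C)[C@@H]34 | intermediate
30 | 3-[(1R,3S,4R,7S,7aR)-4,7-dimethyl-3-(3-methylbutanoyl)-1,3,4,6,7,7a-hexahydrocyclopenta[c]pyran-1-yl]-4-hydroxy-5-methyl-2H-chromen-2-one | O=c1oc2cccc(C)c2c(O)c1[C@@H]3O[C@H](C(=O)CC(C)C)[C@H](C)C4=CC[C@H](C)[C@@H]34 | intermediate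
31 | 4-[(tert-butyldimethylsilyl)oxy]-3-[(1R,4R,7S,7aR)-3-{1-[(tert-butyldimethylsilyl)oxy]-3-methylbutylidene}-4,7-dimethyl-1,3,4,6,7,7a-hexahydrocyclopenta[c]pyran-1-yl]-5-methyl-2H-chromen-2-one (enol ether geometry not defined), formed in the flask | O=c1oc2cccc(C)c2c(O[Si](C)(C)C(C)(C)C)c1[C@@H]3OC(=C(O[Si](C)(C)C(C)(C)C)CC(C)C)[C@H](C)C4=CC[C@H](C)[C@@H]34 | intermediate
32 | 3-[(1R,4R,7S,7aR)-3-{1-[(tert-butyldimethylsilyl)oxy]-3-methylbutylidene}-4,7-dimethyl-1,3,4,6,7,7a-hexahydrocyclopenta[c]pyran-1-yl]-4-hydroxy-5-methyl-2H-chromen-2-one (enol ether geometry not defined) | O=c1oc2cccc(C)c2c(O)c1[C@@H]3OC(=C(O[Si](C)(C)C(C)(C)C)CC(C)C)[C@H](C)C4=CC[C@H](C)[C@@H]34 | intermediate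
33 | spiro-epoxide of the enol ether C=C of 32 (silyloxy-oxirane spiro-fused at the pyran carbon next to the ring oxygen; epoxide configuration not defined), formed in the flask | O=c1oc2cccc(C)c2c(O)c1[C@@H]3OC5(OC5(O[Si](C)(C)C(C)(C)C)CC(C)C)[C@H](C)C4=CC[C@H](C)[C@@H]34 | intermediate
34 | CNP0310889.1: bridged ketal in which coumarin O4 and the pyran oxygen share the carbon that bears the 3-methylbutanoyl group (ketal carbon S, methyl-bearing pyran carbon R, ring-fusion carbon R, O–CH carbon R, methyl-bearing cyclopentene carbon S) | Cc1cccc2oc(=O)c3c(c12)O[C@@]1(C(=O)CC(C)C)O[C@@H]3[C@H]2C(=CC[C@@H]2C)[C@H]1C | target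

**Totals and risks**

Total step count: 23. Longest linear sequence: 17 steps (steps 1–3, 7–13, 17–23).

Most likely to fail, in this order:

1. Step 22. The enolisation may not equilibrate to the ring carbon, so that the silyl enol ether forms on the isobutyl side, or the acidic coumarin hydroxyl may add across the new enol ether before it is oxidised. Fallback: do without a discrete enol derivative. Starting from 30, oxidative cycloetherification under ammonium hypoiodite catalysis (Bu4NI cat., tert-butyl hydroperoxide, EtOAc, 50 °C; the conditions used for oxidative α-C–O coupling of ketones with phenols and carboxylic acids) should lead directly to 34. α-Iodination is reversible, and only the iodide on the ring carbon, whose ionisation the ring oxygen assists, can be displaced by the coumarin oxygen in a 6-membered closure. This fallback sets out from 30, comes back at 34 and makes no compound outside the list (F0).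

2. Step 23. The epoxidation may lose chemoselectivity (attack on the cyclopentene or on the hydroxycoumarin enol), or the opened epoxide may be hydrolysed or lose a proton before the ring closes. Fallback: close the ketal without an oxidant and adjust the oxidation level afterwards. Starting from 32, a catalytic amount of pyridinium p-toluenesulfonate in CH2Cl2 at 0 °C should protonate the enol ether at the silyloxy-bearing carbon (protonation at the ring carbon only returns 30), and the 4-hydroxyl adds to the ring oxocarbenium ion to give the bridged ketal silyl ether F1. HF·pyridine then frees the bridged ketal alcohol F2, and Dess–Martin oxidation comes back to the route at 34.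

3. Step 17. Acetal formation at the hindered, donor-stabilised formyl group may be slow, so that protodesilylation of the allylsilane, exchange at coumarin C4 or 2-oxonia-Cope scrambling competes with ring closure. Fallback: use a more electrophilic aldehyde. Alcohol 20 is combined with the 4-chloro aldehyde 23 under the same silyl triflate activation to give the 4-chlorocoumarinyl methylenepyran F3. The chloride is then exchanged by addition–elimination with NaOMe in MeOH, which comes back to the route at 26.

**Further compounds**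

F0 | step 22 | none | none
F1 | step 23 | bridged ketal of 34 with the side-chain C=O replaced by CH–OSi(t-Bu)Me2 (both epimers at that carbon) | Cc1cccc2oc(=O)c3c(c12)O[C@@]1(C(O[Si](C)(C)C(C)(C)C)CC(C)C)O[C@@H]3[C@H]2C(=CC[C@@H]2C)[C@H]1C
F2 | step 23 | bridged ketal of 34 with the side-chain C=O replaced by CH–OH (both epimers at that carbon) | Cc1cccc2oc(=O)c3c(c12)O[C@@]1(C(O)CC(C)C)O[C@@H]3[C@H]2C(=CC[C@@H]2C)[C@H]1C
F3 | step 17 | 4-chloro analogue of 26: 3-[(2R,3R,5R,6S)-6-[(1R)-1-[(tert-butyldimethylsilyl)oxy]-3-methylbutyl]-5-methyl-4-methylidene-3-[(2S)-pent-4-en-2-yl]oxan-2-yl]-4-chloro-5-methyl-2H-chromen-2-one | O=c1oc2cccc(C)c2c(Cl)c1[C@@H]3O[C@H]([C@H](O[Si](C)(C)C(C)(C)C)CC(C)C)[C@H](C)C(=C)[C@H]3[C@@H](C)CC=C
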